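At the time of reading, the question is how the J charged has divided between J.Q, with its crystals E, J2, and what is still J.

J 0.29 M; X 1.00 equiv; time 1.5 h; volume of the second phase over the first 0.50

    Q ⇌ X, rate k1*([Q] - [X]/K1) per volume of the first phase (K1 = 0.658, k1 = 0.00918 min⁻¹)
    J + Q → J.Q (k2 = 0.169 L mol⁻¹ min⁻¹)
    2 J → J2 (k3 = 0.0464 L mol⁻¹ min⁻¹)
    E ⇌ J.Q, rate k4*(cs4 - [J.Q]) while solid is left; crystals form when [J.Q] > cs4 (cs4 = 38 mM, k4 = 6.21 min⁻¹)

- percent here means J units held: one J2 counts as two
- what is said of J.Q includes E
- where a step has two of a species, its rate is k times that concentration squared, and two are used at each turn
- in the second phase: X; everything else is in the first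
- charges count per volume of the first phase; a concentration in a rate is the amount of a species over the volume of its own phase; every rate counts per litre of the first phase
- E is a solid; its amount is given per volume of the solution
- run time (flask): 1.5 h

- amber: doubling the solubility in step 4, all else as stated
- blue: doubling the dissolution coefficient of step 4, all else as stated
- grey: doubling the transfer coefficient of step 1, all else as stated
- teal: doubling the amount of X, all else as stated

- how much J.Q and E together there is at 1.5 h, in percent of the J charged
- concentration of J.Q in solution at 50 min, in percent of saturation
- the change that raises the amount of J.Q and E together at 1.5 h, in percent of the J charged most ("none" if none brings more than 2 percentage points) (amber / blue / grey / teal / none)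
- amount of J.Q and E together at 1.5 h, in percent of the J charged, after amber

J can go two ways, and at any moment the J going into J.Q over the J going into J2 is f·cQ/cJ, where f, the selectivity factor, is the rate constant of the step to J.Q over twice that of the step to J2, here 1.82. Q starts at zero, so J2 comes first. Call the crossover time the moment when f·cQ/cJ reaches one.

By hand, X crosses at first at 0.00809 M min⁻¹. If you hold cJ at its charge, you get a first answer of 19.7 min. But J has a half-life of 37.2 min by dimerising alone, so put the fall back in: 12.9 min, then 14.6 min. By then J2 has taken up to 28.2 % of the J. If the rest shared evenly, J.Q would get 35.9 %, and I expect a little above that.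

Now turn the settings. The solubility and the dissolution coefficient do not appear in the crossover time, and the crystal step uses neither J nor Q, so I expect no gain from amber or blue. Grey halves the first answer to 9.85 min, and so does teal. But teal has 0.580 M of X behind it against 0.290 M for grey, so I put teal first.

The forecast gives 42 %, 100.5 % of saturation at the earlier time, teal as the best change and 42 % after amber, saying of teal that “it keeps the Q supply high for the whole run”. Its yield is higher than my even-share figure of 35.9 %.

The flask gives 42.7 %, 101 %, teal and 42.7 %. Amber adds 0 percentage points, blue 0 points, grey 7.3 points and teal 19 points. J2 already stands at 43.4 % at 0.750 h, against 47.4 % at 1.50 h. The split read from the states is 0.418 at 0.150 h and 2.34 at 0.750 h, and the crossover time of 14.6 min lies between those readings.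

For the flask with 0.072 M of J, the first answer stays 19.7 min, since feed and cJ scale together, but J now has a half-life of 150 min by dimerising alone, and going round gives 17.4 min, then 17.6 min, with up to 10.5 % gone to J2 by then. That flask holds J.Q and E at 28.6 %, J2 at 29.1 % and J at 42.3 % at 1.50 h.

(The constants used here belong to no real substance; no experiment stands behind them.)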